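**Plan**

1. Retrosynthetic cuts, with atoms numbered as in the target SMILES read from the left (C1–C26; O8, O12, O21, O25): first C17–C18 (ring C), then the three arene bonds C19–C26, C20–C22 and C23–C24, then C13–C26 and C13–C14, then the bridge bonds C6–C13 and C9–C10, and last C6–C18 and C4–C2.
2. Forward order: cyclopentanone (C4, C5, C6, C7, C9), then the bicyclo[3.2.1]octane-3,8-dione by a three-carbon bridge C10–C11–C13, then quaternary C13, then the benzene ring together with the five-membered ring beside it, then ring C.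
3. Enabling feature: the hydroquinone ring (C19, C20, C22, C23, C24, C26) shares its C19–C26 edge with a five-membered ring whose other atoms are C18, C6 and C13. These three atoms are the tether of a 1,6-diyne, so alkyne arms on C18 (C19≡C20) and on C13 (C26≡C24) plus acetylene (C22, C23) give both rings at once, with boron on C20 and C24 standing in for the phenol oxygens.
4. Stereochemistry: C4 from a rhodium/(S)-BINAP conjugate addition; C9 and C6 relayed from C4 (trans enamine alkylation, then a ring closure that can only be cis); C13 from exo-face alkynylation after allylation; C18 dictated by the cage; the Z vinylsilane from a chelated carbomagnesiation.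

Key step: step 17

Remark: the isopropenyltrifluoroborate, the silylated propargyl bromide and the silylethynylbenziodoxolone are taken as purchasable. Bicyclooctane locants appear only inside compound names (C1 = target C6, C2 = C13, C3 = C11, C4 = C10, C5 = C9, C6 = C4, C7 = C5, C8 = C7), and exo there means on the side of the one-carbon C8 bridge.

**Allyl bromide (steps 1–3)**

Step 1
Reactants: 1 prop-2-yn-1-ol; 2 methylmagnesium bromide
Product: 3 (Z)-3-iodo-2-methylprop-2-en-1-ol
Conditions: MeMgBr (2.5 equiv), CuI (10 mol%), THF/Et2O, −10 °C → rt; then I2, −78 → 0 °C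
Reagents that add atoms: iodine (I2), II
Why: Copper-catalysed carbomagnesiation of the propargylic alkoxide adds methyl to the internal carbon and leaves a vinylmagnesium held cis to the CH2O group in a five-membered chelate, so iodinolysis with retention should give the Z vinyl iodide.

Step 2
Reactants: 3 (Z)-3-iodo-2-methylprop-2-en-1-ol
Product: 5 (Z)-2-methyl-3-(trimethylsilyl)prop-2-en-1-ol, via trimethylsilyl ether 4 (not isolated)
Conditions: n-BuLi (1.0 equiv), THF, −78 °C; Me3SiCl (1.05 equiv), −78 → 0 °C; t-BuLi (2.1 equiv), −78 → 0 °C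
Reagents that add atoms: chlorotrimethylsilane, C[Si](C)(C)Cl
Why: Iodine–lithium exchange on the silyl ether gives a configurationally stable vinyllithium that takes the silyl group from the neighbouring oxygen by a 1,4 oxygen-to-carbon shift (retro-Brook rearrangement), which places silicon cis to the CH2O group as the later ring closure demands.

Step 3
Reactants: 5 (Z)-2-methyl-3-(trimethylsilyl)prop-2-en-1-ol
Product: 6 (Z)-(3-bromo-2-methylprop-1-en-1-yl)trimethylsilane
Conditions: CBr4, PPh3, CH2Cl2, 0 °C
Reagents that add atoms: carbon tetrabromide, BrC(Br)(Br)Br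
Why: The Appel reaction substitutes the primary allylic alcohol by SN2 displacement of the oxyphosphonium group and does not touch the alkene geometry.

**Nitroallyl ester (steps 4–5)**

Step 4
Reactants: 7 nitromethane; 8 paraformaldehyde (source of formaldehyde, two equivalents consumed)
Product: 9 2-nitropropane-1,3-diol
Conditions: (CH2O)n (2.0 equiv as CH2O), NaOMe (1.0 equiv), MeOH, 0 °C → rt; then AcOH
Reagents that add atoms: formaldehyde (the second equivalent, released from 8), C=O
Why: A double Henry reaction joins nitromethane to two formaldehyde units in succession and stops at the diol because its sodium nitronate precipitates and cannot add a third time.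

Step 5
Reactants: 9 2-nitropropane-1,3-diol
Product: 11 2-nitroprop-2-en-1-yl pivalate, via bis-pivalate 10 (not isolated)
Conditions: t-BuCOCl (2.1 equiv), CHCl3, reflux; then NaOAc, Et2O, reflux
Reagents that add atoms: pivaloyl chloride, CC(C)(C)C(=O)Cl
Why: Double O-acylation followed by acetate-induced E1cB loss of one pivalate from the β-acyloxy nitroalkane gives the nitroallyl ester, a reagent that can be attacked twice and carries the future C10, C11 and C13.

**Main line (steps 6–19)**

Step 6
Reactants: 12 methyl 2-oxocyclopentane-1-carboxylate; 13 (3-bromoprop-1-yn-1-yl)tri(propan-2-yl)silane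
Product: 14 methyl 2-oxo-1-[3-(triisopropylsilyl)prop-2-yn-1-yl]cyclopentane-1-carboxylate (racemic)
Conditions: K2CO3, acetone, reflux
Reagents that add atoms: none
Why: Alkylation of the soft β-keto ester enolate places the propargyl arm (C18–C20) on the future C6 and, by making that carbon quaternary, leaves the ketone enolisable on one side only.

Step 7
Reactants: 14 methyl 2-oxo-1-[3-(triisopropylsilyl)prop-2-yn-1-yl]cyclopentane-1-carboxylate
Product: 16 methyl 2-oxo-1-[3-(triisopropylsilyl)prop-2-yn-1-yl]cyclopent-3-ene-1-carboxylate (racemic), via silyl enol ether 15 (not isolated)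
Conditions: LiN(iPr)2 (1.1 equiv), THF, −78 °C; Me3SiCl; solvent exchange; Pd(OAc)2 (1.05 equiv), MeCN, rt
Reagents that add atoms: none
Why: Saegusa–Ito oxidation of the only possible silyl enol ether gives the enone with its double bond on the side away from the quaternary carbon, which fixes the carbon that will receive the isopropenyl group.

Step 8
Reactants: 16 methyl 2-oxo-1-[3-(triisopropylsilyl)prop-2-yn-1-yl]cyclopent-3-ene-1-carboxylate; 17 potassium trifluoro(prop-1-en-2-yl)borate
Product: 18 methyl (4S)-2-oxo-4-(prop-1-en-2-yl)-1-[3-(triisopropylsilyl)prop-2-yn-1-yl]cyclopentane-1-carboxylate as both C1 epimers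
Conditions: [Rh(cod)2]PF6 (3 mol%), (S)-BINAP (3.3 mol%), PhMe/H2O (20:1), 105 °C
Reagents that add atoms: none
Why: In this Hayashi–Miyaura conjugate addition the rhodium–(S)-BINAP complex, which delivers alkenyl groups to give (S)-3-substituted cyclopentanones, should set C4 on either enantiomer of 16 because the distant quaternary centre offers little bias, and that centre is erased in step 9.

Step 9
Reactants: 18 methyl (4S)-2-oxo-4-(prop-1-en-2-yl)-1-[3-(triisopropylsilyl)prop-2-yn-1-yl]cyclopentane-1-carboxylate
Product: 19 (4S)-4-(prop-1-en-2-yl)-2-[3-(triisopropylsilyl)prop-2-yn-1-yl]cyclopentan-1-one as both C2 epimers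
Conditions: LiCl, DMSO/H2O, 150 °C
Reagents that add atoms: none
Why: Krapcho dealkoxycarbonylation removes the ester through chloride attack on the methyl group and loss of CO2, merging both diastereomers into one ketone whose C4 centre, being β to the carbonyl, cannot epimerise.

Step 10
Reactants: 19 (4S)-4-(prop-1-en-2-yl)-2-[3-(triisopropylsilyl)prop-2-yn-1-yl]cyclopentan-1-one; 11 2-nitroprop-2-en-1-yl pivalate
Product: 21 (2R,3S)-2-(2-nitroprop-2-en-1-yl)-3-(prop-1-en-2-yl)-5-[3-(triisopropylsilyl)prop-2-yn-1-yl]cyclopentan-1-one as both C5 epimers, via pyrrolidine enamine 20 (not isolated)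
Conditions: pyrrolidine, PhMe, reflux (Dean–Stark); 11, MeCN, −40 °C → rt; aq. AcOH/NaOAc
Reagents that add atoms: none
Why: In this Stork enamine alkylation the enamine forms toward the less substituted α-carbon (C9) and attacks the nitroallyl ester by conjugate addition and loss of pivalate from the face anti to the neighbouring isopropenyl group, which sets C9 trans to C4.

Step 11
Reactants: 21 (2R,3S)-2-(2-nitroprop-2-en-1-yl)-3-(prop-1-en-2-yl)-5-[3-(triisopropylsilyl)prop-2-yn-1-yl]cyclopentan-1-one
Product: 23 (1S,5R,6S)-6-(prop-1-en-2-yl)-1-[3-(triisopropylsilyl)prop-2-yn-1-yl]bicyclo[3.2.1]octane-3,8-dione, via bicyclic potassium nitronate 22 (not isolated)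
Conditions: KOtBu (1.1 equiv), THF/t-BuOH, −40 → 0 °C; then TiCl3 (aq.), NH4OAc, THF/H2O, rt
Reagents that add atoms: water, O
Why: Reversible enolisation funnels through the C6 enolate, whose intramolecular Michael addition (6-endo-trig) to the nitroalkene can only occur on the face cis to the C9 tether and so sets C6 and leaves the isopropenyl group exo, and the resulting nitronate is converted to the ketone by a Nef reaction with trivalent titanium.

Step 12
Reactants: 23 (1S,5R,6S)-6-(prop-1-en-2-yl)-1-[3-(triisopropylsilyl)prop-2-yn-1-yl]bicyclo[3.2.1]octane-3,8-dione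
Product: 24 (4E)-4-[(dimethylamino)methylidene]-6-exo-(prop-1-en-2-yl)-1-[3-(triisopropylsilyl)prop-2-yn-1-yl]bicyclo[3.2.1]octane-3,8-dione (ring centres arranged as in 23)
Conditions: t-BuOCH(NMe2)2 (1.5 equiv), PhMe, 90 °C
Reagents that add atoms: tert-butoxybis(dimethylamino)methane, CC(C)(C)OC(N(C)C)N(C)C
Why: Aminomethylenation with the aminal ester occurs at the less hindered methylene C10 (C13 is neopentylic) and the resulting vinylogous amide removes both C10 hydrogens, so that C13 is the only carbon of the ketone left to enolise.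

Step 13
Reactants: 24 (4E)-4-[(dimethylamino)methylidene]-6-exo-(prop-1-en-2-yl)-1-[3-(triisopropylsilyl)prop-2-yn-1-yl]bicyclo[3.2.1]octane-3,8-dione; 6 (Z)-(3-bromo-2-methylprop-1-en-1-yl)trimethylsilane
Product: 25 2-exo-[(Z)-2-methyl-3-(trimethylsilyl)prop-2-en-1-yl] derivative of 24
Conditions: LiN(iPr)2 (1.1 equiv), THF, −78 °C; 6 (1.3 equiv), −78 → −20 °C
Reagents that add atoms: none
Why: Lithium diisopropylamide deprotonates the vinylogous amide at C13 and the cross-conjugated enolate is alkylated by the allylic bromide in an SN2 reaction on the exo face; the new centre is only temporary because it is enolised again in step 14.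

Step 14
Reactants: 25 2-exo-[(Z)-2-methyl-3-(trimethylsilyl)prop-2-en-1-yl] derivative of 24; 26 1-[(trimethylsilyl)ethynyl]-1,2-benziodoxol-3(1H)-one
Product: 27 (4E)-4-[(dimethylamino)methylidene]-2-exo-ethynyl-2-endo-[(Z)-2-methyl-3-(trimethylsilyl)prop-2-en-1-yl]-6-exo-(prop-1-en-2-yl)-1-(prop-2-yn-1-yl)bicyclo[3.2.1]octane-3,8-dione
Conditions: LiN(iPr)2 (1.2 equiv), THF, −78 → 0 °C; 26 (1.5 equiv), Bu4NF (1.5 equiv), −78 °C; then Bu4NF (2 equiv), rt
Reagents that add atoms: none
Why: Electrophilic α-alkynylation of the ketone enolate by the ethynylbenziodoxolone freed from 26 by fluoride should take place on the exo face, syn to the C7 carbonyl bridge and away from the C4–C5 bridge, which sets C13 with the ethynyl group exo (cis-1,3 to the propargyl arm) and the allyl chain endo, and the excess fluoride also frees the second alkyne.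

Step 15
Reactants: 27 (4E)-4-[(dimethylamino)methylidene]-2-exo-ethynyl-2-endo-[(Z)-2-methyl-3-(trimethylsilyl)prop-2-en-1-yl]-6-exo-(prop-1-en-2-yl)-1-(prop-2-yn-1-yl)bicyclo[3.2.1]octane-3,8-dione
Product: 28 2-exo-ethynyl-2-endo-[(Z)-2-methyl-3-(trimethylsilyl)prop-2-en-1-yl]-6-exo-(prop-1-en-2-yl)-1-(prop-2-yn-1-yl)bicyclo[3.2.1]octane-3,8-dione
Conditions: NaOH (2 M aq.), MeOH, 70 °C
Reagents that add atoms: none
Why: Hydroxide hydrolyses the enaminone to the hydroxymethylene ketone and a retro-Claisen loss of formate frees C10, while the quaternary C13 and the bridgehead centres cannot epimerise.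

Step 16
Reactants: 28 2-exo-ethynyl-2-endo-[(Z)-2-methyl-3-(trimethylsilyl)prop-2-en-1-yl]-6-exo-(prop-1-en-2-yl)-1-(prop-2-yn-1-yl)bicyclo[3.2.1]octane-3,8-dione
Product: 29 bis(pinacolboronate) of 28 carrying boron on both alkyne termini
Conditions: lithium 2,2,6,6-tetramethylpiperidide (3.3 equiv), THF, −78 °C; iPrOBpin (3.5 equiv), −78 → −40 °C; HCl (2 M in Et2O), −78 °C → rt
Reagents that add atoms: 2-isopropoxy-4,4,5,5-tetramethyl-1,3,2-dioxaborolane, CC(C)OB1OC(C)(C)C(C)(C)O1
Why: Deprotonation and borylation of terminal alkynes (acetylide, borate, acid release) is standard, and here the first equivalent of base turns the only enolisable ketone (C11) into its enolate, which protects it, whereas the C7 ketone has no α-hydrogen and is flanked by two branched carbons.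

Step 17
Reactants: 29 bis(pinacolboronate) of 28; 30 acetylene
Product: 31 tetracyclic aryl bis(pinacolboronate) (4,7-diborylindane fused to the bicyclooctanedione through C13 and C6)
Conditions: Cp*RuCl(cod) (10 mol%), HC≡CH (1 atm), ClCH2CH2Cl, rt
Reagents that add atoms: none
Why: The Cp*RuCl fragment (divalent ruthenium) takes up both boryl alkynes of 29 and couples them oxidatively at C19 and C26 to a ruthenacyclopentadiene, which closes the five-membered carbocycle C6–C18–C19–C26–C13; acetylene then inserts and reductive elimination forms C20–C22 and C23–C24, so that the benzene ring is completed in the same catalytic cycle. The closest known reaction type is the Cp*RuCl(cod)-catalysed [2+2+2] cyclotrimerisation of 1,6-diynes with a monoalkyne, in which alkynylboronates are established partners. The carbocycle therefore closes as a five-membered ring by intramolecular oxidative cyclisation across the three-atom tether, and the arene as a six-membered ring by intermolecular insertion of the third alkyne. No stereocentre is created, and the quaternary C6 and C13 and the neutral conditions leave the existing ones untouched. The selectivity needed is cross-trimerisation over dimerisation of 29 and over ene–yne pathways with the isopropenyl and vinylsilane groups. Excess acetylene, the bulky boryl termini and the cis-1,3 placement of the two arms (exo alkyne on C13, CH2–alkyne on C6) should secure it.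

Step 18
Reactants: 31 tetracyclic aryl bis(pinacolboronate)
Product: 33 p-benzoquinone corresponding to 31 (carbonyls at C20 and C24), via hydroquinone 32 (not isolated)
Conditions: NaBO3·4H2O (6 equiv), THF/H2O, rt; extraction under argon; Ag2O (3 equiv), Na2SO4, Et2O, rt
Reagents that add atoms: sodium perborate, [Na+].[O-]OB=O
Why: Perborate oxidises both aryl C–B bonds with retention through a 1,2 shift from boron to oxygen, and Ag2O then takes the electron-rich hydroquinone to the p-quinone, which makes the C18 hydrogens vinylogously acidic.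

Step 19
Reactants: 33 p-benzoquinone corresponding to 31
Product: 34 CNP0287617.1
Conditions: Et3N (0.2 equiv), (CF3)2CHOH, 40 °C
Reagents that add atoms: none
Why: Proposed new method: amine-catalysed tautomerisation of the quinone through loss of a C18 hydrogen should give the ortho-quinone methide (C18=C19 beside the C20 carbonyl), which, activated by hydrogen bonding from the fluorinated alcohol, is attacked at C18 by the silicon-bearing carbon C17 of the Z vinylsilane held on the same face by the C13–C14 tether, the β-silyl cation at C15 then losing silicon to give the C15=C17 alkene and the rearomatised hydroquinone with C18 set by the bridged geometry; the closest known reactions are the base-induced tautomerisation of alkylquinones to ortho-quinone methides with capture by π-nucleophiles and vinylsilane-terminated cation cyclisations.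

**Compound list**

1 | prop-2-yn-1-ol | C#CCO | starting material
2 | methylmagnesium bromide | C[Mg]Br | starting material
3 | (Z)-3-iodo-2-methylprop-2-en-1-ol | OC/C(C)=C\I | intermediate
4 | trimethylsilyl ether of 3 | C[Si](C)(C)OC/C(C)=C\I | intermediate
5 | (Z)-2-methyl-3-(trimethylsilyl)prop-2-en-1-ol | OC/C(C)=C\[Si](C)(C)C | intermediate
6 | (Z)-(3-bromo-2-methylprop-1-en-1-yl)trimethylsilane | BrC/C(C)=C\[Si](C)(C)C | intermediate
7 | nitromethane | C[N+](=O)[O-] | starting material
8 | paraformaldehyde (formaldehyde unit) | C=O | starting material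
9 | 2-nitropropane-1,3-diol | OCC(CO)[N+](=O)[O-] | intermediate
10 | 2-nitropropane-1,3-diyl bis(2,2-dimethylpropanoate) | CC(C)(C)C(=O)OCC(COC(=O)C(C)(C)C)[N+](=O)[O-] | intermediate
11 | 2-nitroprop-2-en-1-yl pivalate | C=C(COC(=O)C(C)(C)C)[N+](=O)[O-] | intermediate
12 | methyl 2-oxocyclopentane-1-carboxylate | COC(=O)C1CCCC1=O | starting material
13 | (3-bromoprop-1-yn-1-yl)tri(propan-2-yl)silane | BrCC#C[Si](C(C)C)(C(C)C)C(C)C | starting material
14 | methyl 2-oxo-1-[3-(triisopropylsilyl)prop-2-yn-1-yl]cyclopentane-1-carboxylate, racemic | COC(=O)C1(CC#C[Si](C(C)C)(C(C)C)C(C)C)CCCC1=O | intermediate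
15 | methyl 1-[3-(triisopropylsilyl)prop-2-yn-1-yl]-2-(trimethylsilyloxy)cyclopent-2-ene-1-carboxylate, racemic | COC(=O)C1(CC#C[Si](C(C)C)(C(C)C)C(C)C)CCC=C1O[Si](C)(C)C | intermediate
16 | methyl 2-oxo-1-[3-(triisopropylsilyl)prop-2-yn-1-yl]cyclopent-3-ene-1-carboxylate, racemic | COC(=O)C1(CC#C[Si](C(C)C)(C(C)C)C(C)C)CC=CC1=O | intermediate
17 | potassium trifluoro(prop-1-en-2-yl)borate | [K+].C=C(C)[B-](F)(F)F | starting material
18 | methyl (4S)-2-oxo-4-(prop-1-en-2-yl)-1-[3-(triisopropylsilyl)prop-2-yn-1-yl]cyclopentane-1-carboxylate, both C1 epimers | C=C(C)[C@H]1CC(CC#C[Si](C(C)C)(C(C)C)C(C)C)(C(=O)OC)C(=O)C1 | intermediate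
19 | (4S)-4-(prop-1-en-2-yl)-2-[3-(triisopropylsilyl)prop-2-yn-1-yl]cyclopentan-1-one, both C2 epimers | C=C(C)[C@H]1CC(CC#C[Si](C(C)C)(C(C)C)C(C)C)C(=O)C1 | intermediate
20 | 1-[(3S)-3-(prop-1-en-2-yl)-5-[3-(triisopropylsilyl)prop-2-yn-1-yl]cyclopent-1-en-1-yl]pyrrolidine | C=C(C)[C@H]1CC(CC#C[Si](C(C)C)(C(C)C)C(C)C)C(N2CCCC2)=C1 | intermediate
21 | (2R,3S)-2-(2-nitroprop-2-en-1-yl)-3-(prop-1-en-2-yl)-5-[3-(triisopropylsilyl)prop-2-yn-1-yl]cyclopentan-1-one, both C5 epimers | C=C(C)[C@H]1CC(CC#C[Si](C(C)C)(C(C)C)C(C)C)C(=O)[C@@H]1CC(=C)[N+](=O)[O-] | intermediate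
22 | potassium nitronate of (1S,5R,6S)-3-nitro-6-(prop-1-en-2-yl)-1-[3-(triisopropylsilyl)prop-2-yn-1-yl]bicyclo[3.2.1]octan-8-one | C=C(C)[C@H]1C[C@@]2(CC#C[Si](C(C)C)(C(C)C)C(C)C)C(=O)[C@@H]1CC(=[N+]([O-])[O-])C2.[K+] | intermediate
23 | (1S,5R,6S)-6-(prop-1-en-2-yl)-1-[3-(triisopropylsilyl)prop-2-yn-1-yl]bicyclo[3.2.1]octane-3,8-dione (isopropenyl exo) | C=C(C)[C@H]1C[C@@]2(CC#C[Si](C(C)C)(C(C)C)C(C)C)C(=O)[C@@H]1CC(=O)C2 | intermediate
24 | (4E)-4-[(dimethylamino)methylidene] derivative of 23 | C=C(C)[C@H]1C[C@@]2(CC#C[Si](C(C)C)(C(C)C)C(C)C)C(=O)[C@@H]1/C(=C\N(C)C)C(=O)C2 | intermediate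
25 | 24 carrying a 2-exo-[(Z)-2-methyl-3-(trimethylsilyl)prop-2-en-1-yl] group | C=C(C)[C@H]1C[C@@]2(CC#C[Si](C(C)C)(C(C)C)C(C)C)C(=O)[C@@H]1/C(=C\N(C)C)C(=O)[C@@H]2C/C(C)=C\[Si](C)(C)C | intermediate
26 | 1-[(trimethylsilyl)ethynyl]-1,2-benziodoxol-3(1H)-one | C[Si](C)(C)C#CI1OC(=O)c2ccccc12 | starting material
27 | (4E)-4-[(dimethylamino)methylidene]-2-exo-ethynyl-2-endo-[(Z)-2-methyl-3-(trimethylsilyl)prop-2-en-1-yl]-6-exo-(prop-1-en-2-yl)-1-(prop-2-yn-1-yl)bicyclo[3.2.1]octane-3,8-dione | C=C(C)[C@H]1C[C@@]2(CC#C)C(=O)[C@@H]1/C(=C\N(C)C)C(=O)[C@@]2(C#C)C/C(C)=C\[Si](C)(C)C | intermediate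
28 | 2-exo-ethynyl-2-endo-[(Z)-2-methyl-3-(trimethylsilyl)prop-2-en-1-yl]-6-exo-(prop-1-en-2-yl)-1-(prop-2-yn-1-yl)bicyclo[3.2.1]octane-3,8-dione | C=C(C)[C@H]1C[C@@]2(CC#C)C(=O)[C@@H]1CC(=O)[C@@]2(C#C)C/C(C)=C\[Si](C)(C)C | intermediate
29 | bis(pinacolboronate) of 28, boron on both alkyne termini | C=C(C)[C@H]1C[C@@]2(CC#CB3OC(C)(C)C(C)(C)O3)C(=O)[C@@H]1CC(=O)[C@@]2(C#CB3OC(C)(C)C(C)(C)O3)C/C(C)=C\[Si](C)(C)C | intermediate
30 | acetylene | C#C | starting material
31 | tetracyclic aryl bis(pinacolboronate): 4,7-diborylindane fused to the bicyclooctanedione, allylsilane chain endo on C13 | C=C(C)[C@H]1C[C@@]23C(=O)[C@@H]1CC(=O)[C@]2(C/C(C)=C\[Si](C)(C)C)c1c(B2OC(C)(C)C(C)(C)O2)ccc(B2OC(C)(C)C(C)(C)O2)c1C3 | intermediate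
32 | hydroquinone corresponding to 31 (OH on C20 and C24) | C=C(C)[C@H]1C[C@@]23C(=O)[C@@H]1CC(=O)[C@]2(C/C(C)=C\[Si](C)(C)C)c1c(O)ccc(O)c1C3 | intermediate
33 | p-benzoquinone corresponding to 32 | C=C(C)[C@H]1C[C@@]23C(=O)[C@@H]1CC(=O)[C@]2(C/C(C)=C\[Si](C)(C)C)C1=C(C3)C(=O)C=CC1=O | intermediate
34 | CNP0287617.1 | C=C(C)[C@H]1C[C@@]23C(=O)[C@@H]1CC(=O)[C@@]21CC(C)=C[C@@H]3c2c(O)ccc(O)c21 | target

**Step count and risks**

Total: 19 steps (1–3 allyl bromide, 4–5 nitroallyl ester, 6–19 main line). Longest linear sequence: 14 steps (12 to 34, steps 6–19).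

Steps most likely to fail:

1. Step 19 (Proposed new method). The tautomeric equilibrium may lie far on the quinone side, and the transient quinone methide may be drained by dimerisation or by oxygen nucleophiles before the weakly nucleophilic vinylsilane closes ring C. Fallback, setting out from 31 and returning at 34: perborate oxidation to 32 followed by Me2SO4/K2CO3 in acetone should give the hydroquinone dimethyl ether F1. DDQ (2,6-dichloropyridine, LiClO4, ClCH2CH2Cl) then abstracts hydride from the only benzylic CH2 (C18), and the methoxy-stabilised benzylic cation is closed by the vinylsilane to the ring-C dimethyl ether F2. (NH4)2Ce(NO3)6 in MeCN/H2O demethylates oxidatively to the quinone of the target F3, and Na2S2O4 reduces it to 34.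

2. Step 17. Oxidative coupling of two alkynes that both end in a bulky boryl group may be slow, so that acetylene self-trimerisation, catalyst deactivation or loss of boron on the metal compete. Fallback, setting out from 28 and returning at 31: N-iodosuccinimide with AgNO3 (10 mol%) in acetone should give the bis(iodoalkyne) F4. The same Cp*RuCl(cod)/acetylene cyclotrimerisation, known for diiododiynes, then gives the diiodoarene F5, and Miyaura borylation (B2pin2, PdCl2(dppf), KOAc, dioxane, 80 °C) leads back to 31. This detour also bypasses step 16.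

3. Step 14. Removal of the remaining endo hydrogen at C13 may be incomplete, or the congested enolate next to the quaternary C6 may fail to add to the iodine-bound alkyne and react at oxygen instead. Fallback, setting out from 25 and returning at 27: the lithium enolate of 25 is treated with monomeric formaldehyde, the smallest electrophile, to give the exo hydroxymethyl compound F6. Dess–Martin periodinane gives the aldehyde F7, Seyferth–Gilbert homologation with the Ohira–Bestmann reagent (K2CO3, MeOH) gives the ethynyl compound still silylated on the propargyl arm F8, and Bu4NF returns to 27.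

**Further compounds**

F1 | step 19 | dimethyl ether of hydroquinone 32 | C=C(C)[C@H]1C[C@@]23C(=O)[C@@H]1CC(=O)[C@]2(C/C(C)=C\[Si](C)(C)C)c1c(OC)ccc(OC)c1C3
F2 | step 19 | dimethyl ether of 34 | C=C(C)[C@H]1C[C@@]23C(=O)[C@@H]1CC(=O)[C@@]21CC(C)=C[C@@H]3c2c(OC)ccc(OC)c21
F3 | step 19 | p-benzoquinone of 34 | C=C(C)[C@H]1C[C@@]23C(=O)[C@@H]1CC(=O)[C@@]21CC(C)=C[C@@H]3C2=C1C(=O)C=CC2=O
F4 | step 17 | bis(iodoalkyne) of 28 | C=C(C)[C@H]1C[C@@]2(CC#CI)C(=O)[C@@H]1CC(=O)[C@@]2(C#CI)C/C(C)=C\[Si](C)(C)C
F5 | step 17 | diiodoarene analogue of 31 (iodine on C20 and C24) | C=C(C)[C@H]1C[C@@]23C(=O)[C@@H]1CC(=O)[C@]2(C/C(C)=C\[Si](C)(C)C)c1c(I)ccc(I)c1C3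
F6 | step 14 | 2-exo-hydroxymethyl derivative of 25 | C=C(C)[C@H]1C[C@@]2(CC#C[Si](C(C)C)(C(C)C)C(C)C)C(=O)[C@@H]1/C(=C\N(C)C)C(=O)[C@@]2(CO)C/C(C)=C\[Si](C)(C)C
F7 | step 14 | 2-exo-formyl derivative of 25 | C=C(C)[C@H]1C[C@@]2(CC#C[Si](C(C)C)(C(C)C)C(C)C)C(=O)[C@@H]1/C(=C\N(C)C)C(=O)[C@@]2(C=O)C/C(C)=C\[Si](C)(C)C
F8 | step 14 | 27 with the triisopropylsilyl group still on the propargyl arm | C=C(C)[C@H]1C[C@@]2(CC#C[Si](C(C)C)(C(C)C)C(C)C)C(=O)[C@@H]1/C(=C\N(C)C)C(=O)[C@@]2(C#C)C/C(C)=C\[Si](C)(C)C
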